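Start from what cannot change: each second end group charged stays in the flask in some form, so write the balance of these groups before anything else.

| setting | dusk | midnight | winter | Thursday's | Tuesday's | Wednesday's | Sunday's | Monday's |
|---|---|---|---|---|---|---|---|---|
| first end groups | 0.28 M | 0.28 M | 0.50 M | 0.28 M | 0.28 M | 0.28 M | 0.60 M | 0.28 M |
| second end groups | 0.308 M | 0.308 M | 0.308 M | 0.500 M | 0.500 M | 1.00 M | 0.308 M | 0.308 M |
| third end groups | 0.11 M | 0.56 M | 0.14 M | 0.140 M | 0.0800 M | 0.400 M | 0.140 M | 0.140 M |
| remark | run made earlier | run made earlier | run made earlier |  |  |  |  |  |
| time |  |  |  | 5.0 min | 5.0 min | 5.0 min | 5.0 min | 5.0 min |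

| run | time / min | links / % | first end groups / % |
|---|---|---|---|
| dusk | 0.500 | 23.0 | 77.3 |
| dusk | 1.00 | 27.2 | 65.2 |
| dusk | 1.50 | 32.6 | 53.9 |
| dusk | 2.00 | 34.0 | 46.7 |
| dusk | 2.50 | 35.5 | 41.9 |
| dusk | 3.00 | 36.7 | 35.9 |
| dusk | 4.00 | 36.8 | 31.3 |
| midnight | 0.500 | 12.2 | 86.9 |
| midnight | 1.00 | 12.7 | 80.4 |
| midnight | 1.50 | 12.4 | 79.0 |
| midnight | 2.00 | 12.0 | 75.9 |
| midnight | 2.50 | 11.3 | 76.1 |
| midnight | 3.00 | 8.7 | 74.7 |
| midnight | 4.00 | 6.1 | 73.1 |
| winter | 0.667 | 18.7 | 74.3 |
| winter | 1.33 | 22.2 | 61.0 |
| winter | 2.00 | 21.1 | 54.8 |
| winter | 3.00 | 18.0 | 46.6 |
| winter | 4.00 | 12.4 | 41.3 |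

(readings scatter by 1 percentage point)

- the numbers in the tables scatter with a standard deviation of 1 percentage point

1. all flasks from highest to lowest amount of links, in percent of the first end groups charged, at 5.0 min (Thursday's / Tuesday's / Wednesday's / Sunday's / Monday's)
2. the amount of links, in percent of the first end groups charged of the flask you put first, at 5.0 min
3. the amount of links, in percent of the first end groups charged of the flask you put last, at 5.0 min

Take the main step by itself. First end groups join second end groups to links one for one, so links cannot pass the smaller charge, which in Wednesday's is the 0.28 M of first end groups.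

Now add the third end groups, which compete for second end groups. In the midnight run, with 0.56 M of them against 0.308 M of second end groups, the links peak at a reading of 12.7%. So subtract their share. Wednesday's keeps 1.00 M less 0.400 M over 0.28 M, which is 2.14. This is the spare ratio: second end groups left after the third end groups take their share, per first end group charged. The other flasks give:

Tuesday's 1.50, Thursday's 1.29, Monday's 0.600, Sunday's 0.280

Last, add the fall of links. In the winter run they drop from 22.2% to 12.4% while first end groups remain, so read this as first end groups attacking links. The side product then holds two first end groups but one second end group, which gives: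

second end groups spent on first end groups = (links + first end groups lost) / 2

The last winter reading gives 35.6% of the first end groups charged, close to that run's spare ratio of 33.6%.

Below a ratio of one, as in Monday's and Sunday's, spare second end groups are the limiting reagent of the main step. Rank the flasks by the ratio, with Wednesday's first and Sunday's last.

The forecast gives Wednesday's > Tuesday's > Thursday's > Monday's > Sunday's, the same ranking, and adds percentages that the ratio does not give: 74% and 6%. Of the last flask it says “Sunday resembles winter with excess A destroying links”, A being first end groups.

The flasks give Wednesday's > Tuesday's > Thursday's > Monday's > Sunday's, with 75.8% in Wednesday's and 7.85% in Sunday's.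

    first end groups + second end groups → links (k = 0.0343 /M/s)
    second end groups + third end groups → links of the second sort (k = 0.111 /M/s)
    first end groups + links → side product (k = 0.0176 /M/s)
    second end groups → decomposed reagent (k = 6.03 × 10⁻⁴ /s)

In Wednesday's, the main step uses first end groups 27 times as fast as the attack on links at 0.122 min, and still 2.6 times as fast at 5.00 min. That flask holds 75.8% as links and 23.3% as side product, counted by the first end groups in it, a split its ratio of 2.14 does not show; the ratio also counts nothing for the 0.0670 M of decomposed reagent in Wednesday's. Raise the third end groups of Wednesday's to 0.68 M and the ratio becomes 1.14, under Thursday's, so expect links somewhat below Thursday's 57.9%. That neighbour flask gives 56.6% of links.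

(Readings and results were computed with made-up constants; scatter was added.)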